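**Retrosynthetic overview**
1. Target 27 ⇒ propanoylation of mono-propanoate 26 ⇒ stereoconvergent Evans–Tishchenko reduction of β-hydroxy ketone 24: the C5–O propanoate bond is formed while C7 and C8 are set (key C–O step).
2. 24 ⇒ lateral acylation of pyranone 22 (ring A) by the anti-aldol imide 19 (C7–C8 bond).
3. 19 ⇒ anti-aldol (C5–C6 bond) on enal 17 ⇒ Wittig olefination of ring-B aldehyde 14.
4. Ring B (12) ⇒ C–O cyclodehydration of triketone 11 ⇒ pentan-3-one plus Weinreb amides 5 (Noyori / Fráter–Seebach) and 10 (Roche ester).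
5. Ring order: ring B is closed first (step 9); ring A is closed separately in one pot (step 15); the two finished pyranones are joined in step 16.

Locants: C2–C8 are the carbons of the non-3-ene chain between the rings (C2 on ring B, C8 on ring A); C2′ and C3′ are the ring-bearing and acetoxy-bearing carbons of the pentan-3-yl acetate arm.
Assumption: ylide 15 and imide 18 are bought, and the MgBr2-catalysed aldol of (S)-18 is taken to give the anti adduct with the C6 configuration shown (if the sense proves opposite, ent-18 is used).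

**Step 1**
Reactants: 1 methyl 3-oxopentanoate
Product: 2 methyl (3S)-3-hydroxypentanoate
Conditions: RuCl2[(S)-BINAP] (0.1 mol%), H2 (50 atm), MeOH, 50 °C
Reagents that add atoms: none
Why: Noyori asymmetric hydrogenation of a β-keto ester; the (S)-BINAP–Ru catalyst selects one carbonyl face and sets C3′ as S.

**Step 2**
Reactants: 2 methyl (3S)-3-hydroxypentanoate
Product: 3 methyl (2S,3S)-3-hydroxy-2-methylpentanoate
Conditions: LDA (2.2 equiv), THF, −78 → −20 °C; MeI, DMPU, −78 → 0 °C; 1 M HCl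
Reagents that add atoms: iodomethane, CI
Why: Fráter–Seebach alkylation; the chelated lithium alkoxide–enolate dianion is methylated anti to the carbinol substituent, which sets C2′ as S (2,3-anti).

**Step 3**
Reactants: 3 methyl (2S,3S)-3-hydroxy-2-methylpentanoate
Product: 4 methyl (2S,3S)-3-[(tert-butyldimethylsilyl)oxy]-2-methylpentanoate
Conditions: TBSCl, imidazole, DMF, rt → 40 °C
Reagents that add atoms: tert-butyldimethylsilyl chloride, CC(C)(C)[Si](C)(C)Cl
Why: Silyl ether formation masks the alcohol for the enolate steps that follow and touches no stereocentre.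

**Step 4**
Reactants: 4 methyl (2S,3S)-3-[(tert-butyldimethylsilyl)oxy]-2-methylpentanoate
Product: 5 (2S,3S)-3-[(tert-butyldimethylsilyl)oxy]-N-methoxy-N,2-dimethylpentanamide
Conditions: MeNH(OMe)·HCl, i-PrMgCl (3 equiv), THF, −20 → 0 °C
Reagents that add atoms: N,O-dimethylhydroxylamine hydrochloride, CNOC.Cl
Why: Weinreb amide formation from an ester with the magnesium amide; the low temperature avoids α-epimerisation.

**Step 5**
Reactants: 6 pentan-3-one; 5 Weinreb amide
Product: 7 (6S,7S)-7-[(tert-butyldimethylsilyl)oxy]-4,6-dimethylnonane-3,5-dione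
Conditions: 6 (1.3 equiv), LDA (1.3 equiv), THF, −78 °C; then 5, −78 → 0 °C; 1 M HCl
Reagents that add atoms: none
Why: Claisen-type C-acylation of the lithium enolate of 6 by a Weinreb amide; the chelated tetrahedral adduct collapses only on work-up, so there is no over-addition, and the new C4 centre is irrelevant because it becomes sp2.

**Step 6**
Reactants: 8 methyl (2S)-3-hydroxy-2-methylpropanoate ((S)-Roche ester)
Product: 9 methyl (2S)-3-[(tert-butyldimethylsilyl)oxy]-2-methylpropanoate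
Conditions: TBSCl, imidazole, CH2Cl2, rt
Reagents that add atoms: tert-butyldimethylsilyl chloride, CC(C)(C)[Si](C)(C)Cl
Why: Silylation of the primary alcohol; the chiral-pool centre becomes C2 of the target.

**Step 7**
Reactants: 9 methyl (2S)-3-[(tert-butyldimethylsilyl)oxy]-2-methylpropanoate
Product: 10 (2S)-3-[(tert-butyldimethylsilyl)oxy]-N-methoxy-N,2-dimethylpropanamide
Conditions: MeNH(OMe)·HCl, i-PrMgCl (3 equiv), THF, −20 °C
Reagents that add atoms: N,O-dimethylhydroxylamine hydrochloride, CNOC.Cl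
Why: Weinreb amide formation, as in step 4, without loss of the α-stereocentre.

**Step 8**
Reactants: 7 β-diketone; 10 Weinreb amide
Product: 11 (2S,8S,9S)-1,9-bis[(tert-butyldimethylsilyl)oxy]-2,4,6,8-tetramethylundecane-3,5,7-trione
Conditions: 7 (1.2 equiv), LDA (2.5 equiv), THF, −78 → −30 °C; then 10, −78 → −20 °C; 1 M HCl
Reagents that add atoms: none
Why: Harris-type γ-acylation of a β-diketone dianion; LDA removes the C4 proton and then a proton of the less hindered C2 methylene (not the branched C6–H), and the terminal carbanion is acylated by the Weinreb amide.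

**Step 9**
Reactants: 11 triketone
Product: 12 2-{(2S)-1-[(tert-butyldimethylsilyl)oxy]propan-2-yl}-6-{(2S,3S)-3-[(tert-butyldimethylsilyl)oxy]pentan-2-yl}-3,5-dimethyl-4H-pyran-4-one
Conditions: PPh3, CCl4, THF, rt → 50 °C
Reagents that add atoms: none
Why: Cyclodehydration of a 1,3,5-triketone to a 4-pyranone (C–O ring closure of ring B) by Appel-type activation of one enol and attack of the other enol oxygen; the neutral conditions keep both silyl ethers and the two flanking stereocentres.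

**Step 10**
Reactants: 12 bis-silyl pyranone
Product: 13 2-[(2S)-1-hydroxypropan-2-yl]-6-[(2S,3S)-3-hydroxypentan-2-yl]-3,5-dimethyl-4H-pyran-4-one
Conditions: HF·pyridine, pyridine, THF, 0 °C → rt
Reagents that add atoms: none
Why: Fluoride-mediated desilylation of both silyl ethers; the pyranone is inert to HF.

**Step 11**
Reactants: 13 pyranone diol
Product: 14 (2R)-2-{6-[(2S,3S)-3-hydroxypentan-2-yl]-3,5-dimethyl-4-oxo-4H-pyran-2-yl}propanal
Conditions: TEMPO (10 mol%), PhI(OAc)2, CH2Cl2, rt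
Reagents that add atoms: none
Why: TEMPO/PhI(OAc)2 oxidation takes the primary alcohol in preference to the hindered secondary one under near-neutral conditions, so the α-stereocentre survives (the descriptor changes to R only through CIP priorities).

**Step 12**
Reactants: 14 pyranone aldehyde (used crude); 15 2-(triphenyl-λ5-phosphanylidene)propanal
Product: 16 (2E,4S)-4-{6-[(2S,3S)-3-hydroxypentan-2-yl]-3,5-dimethyl-4-oxo-4H-pyran-2-yl}-2-methylpent-2-enal
Conditions: toluene, 60 °C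
Reagents that add atoms: none
Why: Wittig olefination with a stabilised ylide gives the (E)-trisubstituted enal that becomes the C3=C4 alkene.

**Step 13**
Reactants: 16 enal alcohol
Product: 17 (2S,3S)-2-{3,5-dimethyl-6-[(2S,3E)-4-methyl-5-oxopent-3-en-2-yl]-4-oxo-4H-pyran-2-yl}pentan-3-yl acetate
Conditions: Ac2O, pyridine, DMAP (cat.), CH2Cl2, 0 °C
Reagents that add atoms: acetic anhydride, CC(=O)OC(C)=O
Why: DMAP-catalysed esterification installs the only acetate of the target before the propanoates are introduced.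

**Step 14**
Reactants: 17 enal acetate; 18 (4S)-4-benzyl-3-propanoyl-1,3-thiazolidine-2-thione
Product: 19 anti-aldol imide as its C5 trimethylsilyl ether
Conditions: MgBr2·OEt2 (20 mol%), Et3N, TMSCl, EtOAc, rt
Reagents that add atoms: chlorotrimethylsilane, C[Si](C)(C)Cl
Why: Evans MgBr2-catalysed anti-aldol by soft enolisation; the auxiliary-controlled magnesium (Z)-enolate adds to the enal to set C6 and C5 (R) in the 5,6-anti relationship, and TMSCl traps the aldolate so the catalyst turns over.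

**Step 15**
Reactants: 6 pentan-3-one; 20 propanoic acid (2 equiv)
Product: 22 2,6-diethyl-3,5-dimethyl-4H-pyran-4-one, via 4,6-dimethylnonane-3,5,7-trione 21 (not isolated)
Conditions: polyphosphoric acid, 100 °C
Reagents that add atoms: none
Why: PPA-mediated double C-acylation of the ketone followed by cyclodehydration of the 1,3,5-triketone (C–O ring closure of ring A) in one pot.

**Step 16**
Reactants: 22 2,6-diethyl-3,5-dimethyl-4H-pyran-4-one; 19 aldol imide
Product: 24 C7-keto C5-hydroxy bis-pyranone (C8 epimers), via O-trimethylsilyl ketone 23 (not isolated)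
Conditions: 22 (3 equiv), LiHMDS (2.9 equiv), THF, −78 °C; then 19, −78 → −40 °C; 1 M HCl, THF, 0 °C, 10 min
Reagents that add atoms: none
Why: Lateral (vinylogous) Claisen acylation of the lithium dienolate of a 2-alkyl-4-pyranone by the acyl thiazolidinethione; a second equivalent of dienolate deprotonates the product at C8, so C8 is obtained as an epimer mixture, and the acid work-up removes the TMS group.

**Step 17**
Reactants: 24 C7-keto C5-hydroxy bis-pyranone (C8 epimers)
Product: 26 C5-propanoate C7-alcohol (single C8 epimer), via propanal hemiacetal 25 (not isolated)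
Conditions: EtCHO (8 equiv), SmI2 (30 mol%), Et3N (20 mol%), THF, −10 → 0 °C
Reagents that add atoms: propanal, CCC=O
Why: Proposed new method: a stereoconvergent (dynamic kinetic) Evans–Tishchenko reduction in which Sm(III) ties the C5 alkoxide to propanal as hemiacetal 25 and to the C7 ketone, the hemiacetal hydride is passed intramolecularly to the carbonyl as the hemiacetal collapses to the C5 propanoate C–O bond (5,7-anti, 7R), and, because C8–H lies between the ketone and the pyranone (a vinylogous β-keto ester that Sm(III)/Et3N enolise readily), the C8 epimers interconvert faster than hydride transfer and the epimer whose fixed hydride trajectory is also Felkin–Anh (pyranone anti to the hydride) reacts faster, funnelling the mixture to the 7,8-anti (8R) product; the closest known reactions are the SmI2-catalysed Evans–Tishchenko reduction of β-hydroxy ketones and the Noyori dynamic kinetic resolution of α-substituted β-keto esters.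

**Step 18**
Reactants: 26 C5-propanoate C7-alcohol
Product: 27 target CNP0295731.1
Conditions: (EtCO)2O, DMAP, pyridine, CH2Cl2, 0 °C → rt
Reagents that add atoms: propanoic anhydride, CCC(=O)OC(=O)CC
Why: DMAP-catalysed esterification of the C7 alcohol; any 1,3-migration of the C5 propanoate is harmless because both oxygens end as propanoates.

**Compound list**
1 | methyl 3-oxopentanoate | CCC(=O)CC(=O)OC | starting material
2 | methyl (3S)-3-hydroxypentanoate | COC(=O)C[C@H](CC)O | intermediate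
3 | methyl (2S,3S)-3-hydroxy-2-methylpentanoate | COC(=O)[C@@H](C)[C@H](CC)O | intermediate
4 | methyl (2S,3S)-3-[(tert-butyldimethylsilyl)oxy]-2-methylpentanoate | COC(=O)[C@@H](C)[C@H](CC)O[Si](C)(C)C(C)(C)C | intermediate
5 | (2S,3S)-3-[(tert-butyldimethylsilyl)oxy]-N-methoxy-N,2-dimethylpentanamide | CON(C)C(=O)[C@@H](C)[C@H](CC)O[Si](C)(C)C(C)(C)C | intermediate
6 | pentan-3-one | CCC(=O)CC | starting material
7 | (6S,7S)-7-[(tert-butyldimethylsilyl)oxy]-4,6-dimethylnonane-3,5-dione (C4 epimers and enol forms) | CCC(=O)C(C)C(=O)[C@@H](C)[C@H](CC)O[Si](C)(C)C(C)(C)C | intermediate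
8 | methyl (2S)-3-hydroxy-2-methylpropanoate ((S)-Roche ester) | OC[C@H](C)C(=O)OC | starting material
9 | methyl (2S)-3-[(tert-butyldimethylsilyl)oxy]-2-methylpropanoate | CC(C)(C)[Si](C)(C)OC[C@H](C)C(=O)OC | intermediate
10 | (2S)-3-[(tert-butyldimethylsilyl)oxy]-N-methoxy-N,2-dimethylpropanamide | CC(C)(C)[Si](C)(C)OC[C@H](C)C(=O)N(C)OC | intermediate
11 | (2S,8S,9S)-1,9-bis[(tert-butyldimethylsilyl)oxy]-2,4,6,8-tetramethylundecane-3,5,7-trione (C4/C6 epimers and enol forms) | CC(C)(C)[Si](C)(C)OC[C@H](C)C(=O)C(C)C(=O)C(C)C(=O)[C@@H](C)[C@H](CC)O[Si](C)(C)C(C)(C)C | intermediate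
12 | 2-{(2S)-1-[(tert-butyldimethylsilyl)oxy]propan-2-yl}-6-{(2S,3S)-3-[(tert-butyldimethylsilyl)oxy]pentan-2-yl}-3,5-dimethyl-4H-pyran-4-one | CC(C)(C)[Si](C)(C)OC[C@H](C)c1oc([C@@H](C)[C@H](CC)O[Si](C)(C)C(C)(C)C)c(C)c(=O)c1C | intermediate
13 | 2-[(2S)-1-hydroxypropan-2-yl]-6-[(2S,3S)-3-hydroxypentan-2-yl]-3,5-dimethyl-4H-pyran-4-one | OC[C@H](C)c1oc([C@@H](C)[C@H](CC)O)c(C)c(=O)c1C | intermediate
14 | (2R)-2-{6-[(2S,3S)-3-hydroxypentan-2-yl]-3,5-dimethyl-4-oxo-4H-pyran-2-yl}propanal | O=C[C@H](C)c1oc([C@@H](C)[C@H](CC)O)c(C)c(=O)c1C | intermediate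
15 | 2-(triphenyl-λ5-phosphanylidene)propanal | CC(C=O)=P(c1ccccc1)(c1ccccc1)c1ccccc1 | starting material
16 | (2E,4S)-4-{6-[(2S,3S)-3-hydroxypentan-2-yl]-3,5-dimethyl-4-oxo-4H-pyran-2-yl}-2-methylpent-2-enal | O=C/C(C)=C/[C@H](C)c1oc([C@@H](C)[C@H](CC)O)c(C)c(=O)c1C | intermediate
17 | (2S,3S)-2-{3,5-dimethyl-6-[(2S,3E)-4-methyl-5-oxopent-3-en-2-yl]-4-oxo-4H-pyran-2-yl}pentan-3-yl acetate | O=C/C(C)=C/[C@H](C)c1oc([C@@H](C)[C@H](CC)OC(C)=O)c(C)c(=O)c1C | intermediate
18 | (4S)-4-benzyl-3-propanoyl-1,3-thiazolidine-2-thione | CCC(=O)N1[C@@H](Cc2ccccc2)CSC1=S | starting material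
19 | (2S,3S)-2-{6-[(2S,3E,5R,6S)-7-[(4S)-4-benzyl-2-sulfanylidene-1,3-thiazolidin-3-yl]-4,6-dimethyl-7-oxo-5-[(trimethylsilyl)oxy]hept-3-en-2-yl]-3,5-dimethyl-4-oxo-4H-pyran-2-yl}pentan-3-yl acetate | O=C([C@@H](C)[C@@H](O[Si](C)(C)C)/C(C)=C/[C@H](C)c1oc([C@@H](C)[C@H](CC)OC(C)=O)c(C)c(=O)c1C)N1[C@@H](Cc2ccccc2)CSC1=S | intermediate
20 | propanoic acid | CCC(=O)O | starting material
21 | 4,6-dimethylnonane-3,5,7-trione | CCC(=O)C(C)C(=O)C(C)C(=O)CC | intermediate (not isolated)
22 | 2,6-diethyl-3,5-dimethyl-4H-pyran-4-one | CCc1oc(CC)c(C)c(=O)c1C | intermediate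
23 | (2S,3S)-2-{6-[(2S,3E,5R,6S,8RS)-8-(6-ethyl-3,5-dimethyl-4-oxo-4H-pyran-2-yl)-4,6-dimethyl-7-oxo-5-[(trimethylsilyl)oxy]non-3-en-2-yl]-3,5-dimethyl-4-oxo-4H-pyran-2-yl}pentan-3-yl acetate | O=C([C@@H](C)[C@@H](O[Si](C)(C)C)/C(C)=C/[C@H](C)c1oc([C@@H](C)[C@H](CC)OC(C)=O)c(C)c(=O)c1C)C(C)c1oc(CC)c(C)c(=O)c1C | intermediate (not isolated)
24 | (2S,3S)-2-{6-[(2S,3E,5R,6S,8RS)-8-(6-ethyl-3,5-dimethyl-4-oxo-4H-pyran-2-yl)-5-hydroxy-4,6-dimethyl-7-oxonon-3-en-2-yl]-3,5-dimethyl-4-oxo-4H-pyran-2-yl}pentan-3-yl acetate | O=C([C@@H](C)[C@@H](O)/C(C)=C/[C@H](C)c1oc([C@@H](C)[C@H](CC)OC(C)=O)c(C)c(=O)c1C)C(C)c1oc(CC)c(C)c(=O)c1C | intermediate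
25 | (2S,3S)-2-{6-[(2S,3E,5R,6S,8RS)-8-(6-ethyl-3,5-dimethyl-4-oxo-4H-pyran-2-yl)-5-(1-hydroxypropoxy)-4,6-dimethyl-7-oxonon-3-en-2-yl]-3,5-dimethyl-4-oxo-4H-pyran-2-yl}pentan-3-yl acetate (samarium-bound in the flask) | O=C([C@@H](C)[C@@H](OC(O)CC)/C(C)=C/[C@H](C)c1oc([C@@H](C)[C@H](CC)OC(C)=O)c(C)c(=O)c1C)C(C)c1oc(CC)c(C)c(=O)c1C | intermediate (not isolated)
26 | (2S,3S)-2-{6-[(2S,3E,5R,6R,7R,8R)-8-(6-ethyl-3,5-dimethyl-4-oxo-4H-pyran-2-yl)-7-hydroxy-4,6-dimethyl-5-(propanoyloxy)non-3-en-2-yl]-3,5-dimethyl-4-oxo-4H-pyran-2-yl}pentan-3-yl acetate | O[C@H]([C@@H](C)[C@@H](OC(=O)CC)/C(C)=C/[C@H](C)c1oc([C@@H](C)[C@H](CC)OC(C)=O)c(C)c(=O)c1C)[C@@H](C)c1oc(CC)c(C)c(=O)c1C | intermediate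
27 | (2S,3S)-2-{6-[(2S,3E,5R,6R,7R,8R)-8-(6-ethyl-3,5-dimethyl-4-oxo-4H-pyran-2-yl)-4,6-dimethyl-5,7-bis(propanoyloxy)non-3-en-2-yl]-3,5-dimethyl-4-oxo-4H-pyran-2-yl}pentan-3-yl acetate (CNP0295731.1) | CCC(=O)O[C@H]([C@@H](C)[C@@H](OC(=O)CC)/C(C)=C/[C@H](C)c1oc([C@@H](C)[C@H](CC)OC(C)=O)c(C)c(=O)c1C)[C@@H](C)c1oc(CC)c(C)c(=O)c1C | target

**Totals and risks**
Total step count: 18. Longest linear sequence: 15 (steps 1–5, 8–14, 16–18).

Step 17 (the proposed new step). Risk: C8 may epimerise more slowly than hydride is transferred, which would leave a C8-epimeric product mixture; retro-aldol of 24 is a second concern. The fallback uses known chemistry only, sets out from 14 and comes back at 27. Aldehyde 14 is condensed with commercial diethyl (3-oxopentan-2-yl)phosphonate (Ba(OH)2, wet THF, rt, Horner–Wadsworth–Emmons) to the ring-B ethyl enone F1, which is acetylated (Ac2O, pyridine) to the enone acetate F2. C8 is then taken from the chiral pool instead of being set dynamically. (R)-Roche ester is silylated and amidated as in steps 6 and 7 to the silyl ester F3 and the Weinreb amide F4. F4 acylates the LDA dianion of commercial 4-methylheptane-3,5-dione to the ring-A triketone F5. Ph3P/CCl4 gives the silyloxy pyranone F6, HF·pyridine the pyranone alcohol F7 and Dess–Martin oxidation the ring-A aldehyde F8. The (Z)-enol borinate of F2 (Bu2BOTf, i-Pr2NEt, −78 °C; matched Ipc2BOTf if needed) adds to F8 in a syn-aldol with the usual anti-Felkin preference of (Z)-enolates, giving the β-hydroxy enone F9 (6,7-syn, 7,8-anti). An ordinary Evans–Tishchenko reduction (SmI2 cat., EtCHO) gives the 5,7-anti diol 7-propanoate F10, and propanoylation of its C5 hydroxyl as in step 18 gives 27.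

Step 16. Risk: a crowded C–C bond between a secondary lateral carbanion and an α-branched acyl donor, and a base-sensitive partner (acetate, β-silyloxy imide, acidic lateral C–H of ring B). The fallback sets out from 19 and comes back at 23. The imide is reduced (DIBAL-H, 1.1 equiv, CH2Cl2, −78 °C, short contact) to the silyloxy aldehyde F11. The lithium dienolate of 22 (1.2 equiv) adds to it at −78 °C in a lateral aldol, which uses a far less hindered electrophile and needs no second equivalent of base, to give the epimeric carbinols F12. Dess–Martin oxidation (NaHCO3-buffered) gives 23, which is desilylated as in step 16.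

Step 8. Risk: β-elimination of the silyloxy Weinreb amide by the strongly basic dianion, and incomplete terminal regioselectivity. The fallback sets out from 9 (with 7) and comes back at 11. Ester 9 is reduced (DIBAL-H, CH2Cl2, −78 °C) to the silyloxy aldehyde F13. The dianion of 7 is added to it at −78 °C (aldol) to give the hydroxy diketone F14, and Dess–Martin oxidation gives triketone 11.

**Further compounds**
F1 | step 17 | ring-B ethyl enone, (4E,6S)-6-{6-[(2S,3S)-3-hydroxypentan-2-yl]-3,5-dimethyl-4-oxo-4H-pyran-2-yl}-4-methylhept-4-en-3-one | CCC(=O)/C(C)=C/[C@H](C)c1oc([C@@H](C)[C@H](CC)O)c(C)c(=O)c1C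
F2 | step 17 | enone acetate, (2S,3S)-2-{3,5-dimethyl-6-[(2S,3E)-4-methyl-5-oxohept-3-en-2-yl]-4-oxo-4H-pyran-2-yl}pentan-3-yl acetate | CCC(=O)/C(C)=C/[C@H](C)c1oc([C@@H](C)[C@H](CC)OC(C)=O)c(C)c(=O)c1C
F3 | step 17 | silyl ester, methyl (2R)-3-[(tert-butyldimethylsilyl)oxy]-2-methylpropanoate | CC(C)(C)[Si](C)(C)OC[C@@H](C)C(=O)OC
F4 | step 17 | Weinreb amide, (2R)-3-[(tert-butyldimethylsilyl)oxy]-N-methoxy-N,2-dimethylpropanamide | CC(C)(C)[Si](C)(C)OC[C@@H](C)C(=O)N(C)OC
F5 | step 17 | ring-A triketone, (2R)-1-[(tert-butyldimethylsilyl)oxy]-2,4,6-trimethylnonane-3,5,7-trione | CC(C)(C)[Si](C)(C)OC[C@@H](C)C(=O)C(C)C(=O)C(C)C(=O)CC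
F6 | step 17 | silyloxy pyranone, 2-{(2R)-1-[(tert-butyldimethylsilyl)oxy]propan-2-yl}-6-ethyl-3,5-dimethyl-4H-pyran-4-one | CC(C)(C)[Si](C)(C)OC[C@@H](C)c1oc(CC)c(C)c(=O)c1C
F7 | step 17 | pyranone alcohol, 2-ethyl-6-[(2R)-1-hydroxypropan-2-yl]-3,5-dimethyl-4H-pyran-4-one | OC[C@@H](C)c1oc(CC)c(C)c(=O)c1C
F8 | step 17 | ring-A aldehyde, (2S)-2-(6-ethyl-3,5-dimethyl-4-oxo-4H-pyran-2-yl)propanal | O=C[C@@H](C)c1oc(CC)c(C)c(=O)c1C
F9 | step 17 | β-hydroxy enone, (2S,3S)-2-{6-[(2S,3E,6R,7S,8R)-8-(6-ethyl-3,5-dimethyl-4-oxo-4H-pyran-2-yl)-7-hydroxy-4,6-dimethyl-5-oxonon-3-en-2-yl]-3,5-dimethyl-4-oxo-4H-pyran-2-yl}pentan-3-yl acetate | O[C@H]([C@@H](C)C(=O)/C(C)=C/[C@H](C)c1oc([C@@H](C)[C@H](CC)OC(C)=O)c(C)c(=O)c1C)[C@@H](C)c1oc(CC)c(C)c(=O)c1C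
F10 | step 17 | 5,7-anti diol 7-propanoate, (2S,3S)-2-{6-[(2S,3E,5R,6S,7R,8R)-8-(6-ethyl-3,5-dimethyl-4-oxo-4H-pyran-2-yl)-5-hydroxy-4,6-dimethyl-7-(propanoyloxy)non-3-en-2-yl]-3,5-dimethyl-4-oxo-4H-pyran-2-yl}pentan-3-yl acetate | CCC(=O)O[C@H]([C@@H](C)[C@@H](O)/C(C)=C/[C@H](C)c1oc([C@@H](C)[C@H](CC)OC(C)=O)c(C)c(=O)c1C)[C@@H](C)c1oc(CC)c(C)c(=O)c1C
F11 | step 16 | silyloxy aldehyde, (2S,3S)-2-{6-[(2S,3E,5R,6S)-4,6-dimethyl-7-oxo-5-[(trimethylsilyl)oxy]hept-3-en-2-yl]-3,5-dimethyl-4-oxo-4H-pyran-2-yl}pentan-3-yl acetate | O=C[C@@H](C)[C@@H](O[Si](C)(C)C)/C(C)=C/[C@H](C)c1oc([C@@H](C)[C@H](CC)OC(C)=O)c(C)c(=O)c1C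
F12 | step 16 | epimeric carbinols, (2S,3S)-2-{6-[(2S,3E,5R,6R)-8-(6-ethyl-3,5-dimethyl-4-oxo-4H-pyran-2-yl)-7-hydroxy-4,6-dimethyl-5-[(trimethylsilyl)oxy]non-3-en-2-yl]-3,5-dimethyl-4-oxo-4H-pyran-2-yl}pentan-3-yl acetate (C7 and C8 mixed) | OC([C@@H](C)[C@@H](O[Si](C)(C)C)/C(C)=C/[C@H](C)c1oc([C@@H](C)[C@H](CC)OC(C)=O)c(C)c(=O)c1C)C(C)c1oc(CC)c(C)c(=O)c1C
F13 | step 8 | silyloxy aldehyde, (2S)-3-[(tert-butyldimethylsilyl)oxy]-2-methylpropanal | CC(C)(C)[Si](C)(C)OC[C@H](C)C=O
F14 | step 8 | hydroxy diketone, (2S,8S,9S)-1,9-bis[(tert-butyldimethylsilyl)oxy]-3-hydroxy-2,4,6,8-tetramethylundecane-5,7-dione (C3, C4, C6 mixed) | CC(C)(C)[Si](C)(C)OC[C@H](C)C(O)C(C)C(=O)C(C)C(=O)[C@@H](C)[C@H](CC)O[Si](C)(C)C(C)(C)C
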